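**Retrosynthetic overview**

1. Numbering: C1 ring-fusion C(CH3), C2 C=O, C3 CH2, C4 C(OH)(i-Pr), C5 ring-fusion CH, C6 CH–O, C7 CH2, C8 C(CH3)=C9H, C10 CH2. The strategy rests on the seven-membered ring C1–C5–C6–C7–C8–C9–C10: at the C6-ketone level it is a cyclohepta-1,4-diene (C5=C6 enol, C8=C9) around C7, so C1–C10 is a Cope bond and C6–C7–C8 a cyclopropane.
2. Endgame from the vinylogous silyl ester 16: C6–O ester, C6–H (hydroxyl-directed reduction), C5–H (desilylation), C4–i-Pr (organocerium addition), C2 ketal removed last.
3. Key disconnection C1–C10: 16 arises from the cis-1-siloxy-1-cyclopentenyl-2-methyl-2-vinylcyclopropane 15 by a [3,3] shift, which closes the seven-membered ring and creates quaternary C1.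
4. 15 comes from a (1E)-silyl trienol ether by hydroxyl-directed CH2 transfer (C7 from CH2I2); the trienol ether comes from a tiglyl dienone by γ-deprotonation; the C5–C6 bond is made by Nozaki–Hiyama–Kishi coupling of a 2-iodocyclopentenyl ester with tiglic aldehyde. C4 is held as a CBS-set carbinol until the cyclopropane is in place, because in the ene-dione the C1 methyl and C3–H2 would be the acidic sites.
5. Ring order: five-membered ring (from 2-methylcyclopent-2-en-1-one), then the three-membered ring, then the seven-membered ring.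

Key step: step 12

Remark: the target SMILES is read as (1R,4R,5S,6S) in this numbering, that is trans ring fusion (C1–CH3 anti to C5–H), C4–OH syn to C1–CH3, and C6–O anti to C1–CH3 (H6 anti to H5).

**Route**

Step 1
Reactants: 1 2-methylcyclopent-2-en-1-one
Product: 2 6-methyl-1,4-dioxaspiro[4.4]non-6-ene
Conditions: (Me3SiOCH2)2, Me3SiOTf (cat.), CH2Cl2, −78 → −20 °C
Reagents that add atoms: 1,2-bis(trimethylsilyloxy)ethane C[Si](C)(C)OCCO[Si](C)(C)C
Why: Aprotic silyl-triflate-catalysed ketalisation (Noyori conditions) converts the enone carbonyl into the dioxolane without moving the C=C bond out of the 2,3-position, so the ketal ends up on the carbon next to the methyl-bearing alkene carbon (future C2 next to C1).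

Step 2
Reactants: 2 6-methyl-1,4-dioxaspiro[4.4]non-6-ene
Product: 3 6-methyl-1,4-dioxaspiro[4.4]non-6-en-8-one
Conditions: t-BuOOH, dirhodium tetracaprolactamate Rh2(C6H10NO)4 (cat.), K2CO3, CH2Cl2, rt
Reagents that add atoms: tert-butyl hydroperoxide CC(C)(C)OO
Why: Allylic C–H oxidation of a cycloalkene to the enone: C8 is the only allylic ring methylene (the other flank of the alkene is the ketal carbon), so the new carbonyl (future C4) is placed next to the vinylic CH (future C5) under basic conditions that leave the ketal intact.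

Step 3
Reactants: 3 6-methyl-1,4-dioxaspiro[4.4]non-6-en-8-one
Product: 4 7-iodo-6-methyl-1,4-dioxaspiro[4.4]non-6-en-8-one
Conditions: I2, pyridine, DMAP (cat.), CH2Cl2, 0 °C → rt
Reagents that add atoms: iodine II
Why: α-Iodination of a cyclic enone by amine conjugate addition, iodination of the enolate and elimination installs the halide at the only vinylic C–H, the position that will carry C6.

Step 4
Reactants: 4 7-iodo-6-methyl-1,4-dioxaspiro[4.4]non-6-en-8-one
Product: 5 (8S)-7-iodo-6-methyl-1,4-dioxaspiro[4.4]non-6-en-8-ol
Conditions: (R)-2-methyl-CBS-oxazaborolidine (cat.), BH3·SMe2, THF, −20 °C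
Reagents that add atoms: none
Why: Corey–Bakshi–Shibata reduction of a 2-iodocycloalkenone, in which the iodoalkene acts as the large group, should give the (8S)-allylic alcohol in high enantiomeric purity; this temporary stereocentre (future C4) removes the in-ring enone before step 8 and later directs the cyclopropanation.

Step 5
Reactants: 5 (8S)-7-iodo-6-methyl-1,4-dioxaspiro[4.4]non-6-en-8-ol
Product: 6 (8S)-7-iodo-6-methyl-1,4-dioxaspiro[4.4]non-6-en-8-yl 2,2-dimethylpropanoate
Conditions: PivCl, pyridine, DMAP (cat.), CH2Cl2, 0 °C → rt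
Reagents that add atoms: pivaloyl chloride CC(C)(C)C(Cl)=O
Why: Acylation of the secondary allylic alcohol; a pivalate has no α-hydrogen and is slow in acyl transfer, so it should survive the chromium coupling and the amide base and can be removed reductively without acid or fluoride.

Step 6
Reactants: 6 (8S)-7-iodo-6-methyl-1,4-dioxaspiro[4.4]non-6-en-8-yl 2,2-dimethylpropanoate; 7 (E)-2-methylbut-2-enal (tiglic aldehyde)
Product: 8 (8S)-7-[(2E)-1-hydroxy-2-methylbut-2-en-1-yl]-6-methyl-1,4-dioxaspiro[4.4]non-6-en-8-yl 2,2-dimethylpropanoate (both carbinol epimers)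
Conditions: CrCl2, NiCl2 (cat.), DMF, rt
Reagents that add atoms: none
Why: Nozaki–Hiyama–Kishi coupling: nickel-catalysed formation of the alkenylchromium reagent from the hindered iodide and its 1,2-addition to the enal form the C5–C6 bond in the presence of the ester and the ketal; the new carbinol centre is of no consequence because it is oxidised in step 7.

Step 7
Reactants: 8 (8S)-7-[(2E)-1-hydroxy-2-methylbut-2-en-1-yl]-6-methyl-1,4-dioxaspiro[4.4]non-6-en-8-yl 2,2-dimethylpropanoate
Product: 9 (8S)-6-methyl-7-[(2E)-2-methylbut-2-enoyl]-1,4-dioxaspiro[4.4]non-6-en-8-yl 2,2-dimethylpropanoate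
Conditions: Dess–Martin periodinane, NaHCO3, CH2Cl2, 0 °C
Reagents that add atoms: none
Why: Dess–Martin oxidation of the bis-allylic alcohol under buffered, non-acidic conditions gives the cross-conjugated dienone without ionising the substrate or triggering a Nazarov closure.

Step 8
Reactants: 9 (8S)-6-methyl-7-[(2E)-2-methylbut-2-enoyl]-1,4-dioxaspiro[4.4]non-6-en-8-yl 2,2-dimethylpropanoate
Product: 11 (8S)-7-[(1E)-1-(tert-butyldimethylsilyloxy)-2-methylbuta-1,3-dien-1-yl]-6-methyl-1,4-dioxaspiro[4.4]non-6-en-8-yl 2,2-dimethylpropanoate, via potassium dienolate 10 (not isolated)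
Conditions: KN(SiMe3)2, THF, −78 °C; then TBSOTf, −78 °C
Reagents that add atoms: tert-butyldimethylsilyl trifluoromethanesulfonate CC(C)(C)[Si](C)(C)OS(=O)(=O)C(F)(F)F
Why: γ-Deprotonation of the tiglyl enone (vinylogous enolisation) and O-silylation: the carbonyl is conjugated only with the side-chain alkene because the tetrasubstituted ring alkene is twisted out of plane, so C10–H3 is the one acidic site, and the s-trans enone conformer (ring next to C9–H, not next to the C8 methyl) should lead to the (1E) enol ether in which the cyclopentenyl and vinyl groups are cis.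

Step 9
Reactants: 11 (8S)-7-[(1E)-1-(tert-butyldimethylsilyloxy)-2-methylbuta-1,3-dien-1-yl]-6-methyl-1,4-dioxaspiro[4.4]non-6-en-8-yl 2,2-dimethylpropanoate
Product: 12 (8S)-7-[(1E)-1-(tert-butyldimethylsilyloxy)-2-methylbuta-1,3-dien-1-yl]-6-methyl-1,4-dioxaspiro[4.4]non-6-en-8-ol
Conditions: i-Bu2AlH, CH2Cl2, −78 °C; aqueous potassium sodium tartrate work-up
Reagents that add atoms: none
Why: Reductive cleavage of the pivalate at low temperature frees the C4 hydroxyl under conditions to which a TBS enol ether and the ketal are inert.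

Step 10
Reactants: 12 (8S)-7-[(1E)-1-(tert-butyldimethylsilyloxy)-2-methylbuta-1,3-dien-1-yl]-6-methyl-1,4-dioxaspiro[4.4]non-6-en-8-ol; 13 diiodomethane
Product: 14 (8S)-7-[(1S,2R)-1-(tert-butyldimethylsilyloxy)-2-methyl-2-vinylcyclopropyl]-6-methyl-1,4-dioxaspiro[4.4]non-6-en-8-ol
Conditions: Et2Zn, CH2Cl2, −10 → 0 °C
Reagents that add atoms: none
Why: Hydroxyl-directed Simmons–Smith cyclopropanation: the zinc alkoxide at C4 should deliver CH2 to the electron-rich enol ether alkene on its face turned toward C4, in the rotamer that keeps the bulky OTBS away from the carbinol oxygen, so the (8S)-carbinol is expected to give the (1S,2R) cyclopropane; syn addition carries the (1E) geometry into the cis relationship of cyclopentenyl and vinyl, the ring alkene being screened on both faces by the perpendicular enol ether and the vinyl group being unactivated.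

Step 11
Reactants: 14 (8S)-7-[(1S,2R)-1-(tert-butyldimethylsilyloxy)-2-methyl-2-vinylcyclopropyl]-6-methyl-1,4-dioxaspiro[4.4]non-6-en-8-ol
Product: 15 7-[(1S,2R)-1-(tert-butyldimethylsilyloxy)-2-methyl-2-vinylcyclopropyl]-6-methyl-1,4-dioxaspiro[4.4]non-6-en-8-one (cis-divinyl isomer)
Conditions: Dess–Martin periodinane, pyridine, CH2Cl2, 0 °C
Reagents that add atoms: none
Why: Dess–Martin oxidation of the allylic alcohol restores the C4 carbonyl and removes the auxiliary stereocentre under buffered conditions that a cyclopropyl silyl ether tolerates.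

Step 12
Reactants: 15 7-[(1S,2R)-1-(tert-butyldimethylsilyloxy)-2-methyl-2-vinylcyclopropyl]-6-methyl-1,4-dioxaspiro[4.4]non-6-en-8-one
Product: 16 (1R)-bicyclic vinylogous silyl ester: C4 ketone, C5=C6 TBS enol ether, C2 ethylene ketal, C8=C9 alkene, methyl groups on C1 and C8
Conditions: toluene (degassed, trace Et3N), 100–110 °C, sealed tube
Reagents that add atoms: none
Why: On heating, the ring alkene C1=C5 and the vinyl group C9=C10 fold over the three-membered ring in a boat array and the strained C6–C8 bond breaks as C1–C10 forms in a concerted [3,3] sigmatropic shift, leaving C5=C6 as the TBS enol ether conjugated to the C4 ketone and C8=C9 as the trisubstituted alkene. The closest known reaction type is the divinylcyclopropane–cycloheptadiene rearrangement of oxygen-substituted cis-1-cycloalkenyl-2-vinylcyclopropanes, including cyclopentenyl cases that generate an angular methyl group. The seven-membered ring (C1, C5, C6, C7, C8, C9, C10) is closed by this pericyclic ring expansion of the cyclopropane, the new σ-bond being made suprafacially on both allyl halves, not by an ionic or radical cyclisation. C1 is the only stereocentre formed (C6 and C8 become trigonal): for the (1S,2R) cyclopropane a single boat is possible, in which C10 reaches the face of C1 that gives the 1R configuration, so the cyclopropane chirality is transferred to the quaternary carbon. The step needs the cis-divinyl isomer of one absolute configuration, which is secured by the stereospecific methylene transfer to the (1E) enol ether in step 10 and by purification of 14, and it needs a temperature below that of homolytic one-centre epimerisation, which would racemise the material. The siloxy donor on C6 and the enone acceptor ending at C1 polarise the shift and should offset the penalty of the C1 methyl pointing toward the C7 methylene in the boat.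

Step 13
Reactants: 16 (1R)-bicyclic vinylogous silyl ester; 17 isopropylmagnesium chloride
Product: 19 (1R,4R,5R)-4-hydroxy-4-isopropyl C6 ketone with C2 ethylene ketal and C8=C9 alkene (trans-fused β-hydroxy ketone), via tertiary carbinol 18 (not isolated)
Conditions: CeCl3, THF, −78 °C; then AcOH, Bu4NF, −78 → 0 °C
Reagents that add atoms: none
Why: Organocerium 1,2-addition to the carbonyl of the vinylogous silyl ester (no enolisation of C3–H2, no conjugate addition) is expected from the face anti to the pseudo-axial C1 methyl, placing the hydroxyl syn to it (4R); buffered fluoride then unmasks the C6 ketone by C5 protonation without ionising the tertiary allylic alcohol, and the epimerisable C5 centre should settle in the trans-fused arrangement in which C6 is anti to the isopropyl group and hydrogen-bonded to the C4 hydroxyl.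

Step 14
Reactants: 19 (1R,4R,5R)-trans-fused β-hydroxy ketone
Product: 20 (1R,4R,5S,6S)-4,6-diol with C2 ethylene ketal and C8=C9 alkene
Conditions: Me4NBH(OAc)3, MeCN/AcOH, −30 °C
Reagents that add atoms: none
Why: Hydroxyl-directed triacetoxyborohydride reduction (Evans–Saksena): after exchange at the tertiary C4 hydroxyl, which sits on the C1-methyl side of the C6 carbonyl plane in the trans-fused system, hydride is delivered intramolecularly to that face (the one an external hydride would avoid because of the syn-axial methyl), giving the 6S alcohol with H6 anti to H5.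

Step 15
Reactants: 20 (1R,4R,5S,6S)-4,6-diol; 21 4-acetoxybenzoyl chloride
Product: 22 (1R,4R,5S,6S)-C6 4-acetoxybenzoate with free C4 hydroxyl and C2 ethylene ketal
Conditions: pyridine, DMAP (cat.), CH2Cl2, 0 °C → rt
Reagents that add atoms: none
Why: DMAP-catalysed acylation with the acid chloride takes the secondary C6 hydroxyl only, the tertiary C4 hydroxyl being inert under these conditions, and the phenol is carried as its acetate.

Step 16
Reactants: 22 (1R,4R,5S,6S)-C6 4-acetoxybenzoate
Product: 24 (3R,3aS,4S,8aR)-3-hydroxy-6,8a-dimethyl-1-oxo-3-(propan-2-yl)-1,2,3,3a,4,5,8,8a-octahydroazulen-4-yl 4-hydroxybenzoate (CNP0238517.1), via phenol ketal 23 (not isolated)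
Conditions: pyrrolidine, CH2Cl2, rt; then 2 M HCl (aq), THF, rt
Reagents that add atoms: water O
Why: Aminolysis cleaves the aryl acetate far faster than the hindered alkyl benzoate, and acid-catalysed hydrolysis of the dioxolane then releases the C2 ketone at room temperature, conditions chosen to leave the tertiary β-hydroxy ketone and the trisubstituted alkene untouched.

**Compound list**

1 | 2-methylcyclopent-2-en-1-one | CC1=CCCC1=O | starting material
2 | 6-methyl-1,4-dioxaspiro[4.4]non-6-ene | CC1=CCCC12OCCO2 | intermediate
3 | 6-methyl-1,4-dioxaspiro[4.4]non-6-en-8-one | CC1=CC(=O)CC12OCCO2 | intermediate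
4 | 7-iodo-6-methyl-1,4-dioxaspiro[4.4]non-6-en-8-one | CC1=C(I)C(=O)CC12OCCO2 | intermediate
5 | (8S)-7-iodo-6-methyl-1,4-dioxaspiro[4.4]non-6-en-8-ol | CC1=C(I)[C@@H](O)CC12OCCO2 | intermediate
6 | (8S)-7-iodo-6-methyl-1,4-dioxaspiro[4.4]non-6-en-8-yl 2,2-dimethylpropanoate | CC1=C(I)[C@@H](OC(=O)C(C)(C)C)CC12OCCO2 | intermediate
7 | (E)-2-methylbut-2-enal (tiglic aldehyde) | C/C=C(\C)C=O | starting material
8 | (8S)-7-[(2E)-1-hydroxy-2-methylbut-2-en-1-yl]-6-methyl-1,4-dioxaspiro[4.4]non-6-en-8-yl 2,2-dimethylpropanoate, both carbinol epimers | CC1=C(C(O)C(/C)=C/C)[C@@H](OC(=O)C(C)(C)C)CC12OCCO2 | intermediate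
9 | (8S)-6-methyl-7-[(2E)-2-methylbut-2-enoyl]-1,4-dioxaspiro[4.4]non-6-en-8-yl 2,2-dimethylpropanoate | CC1=C(C(=O)C(/C)=C/C)[C@@H](OC(=O)C(C)(C)C)CC12OCCO2 | intermediate
10 | potassium (1E)-2-methyl-1-[(8S)-6-methyl-8-(pivaloyloxy)-1,4-dioxaspiro[4.4]non-6-en-7-yl]buta-1,3-dien-1-olate | CC1=C(/C([O-])=C(/C)C=C)[C@@H](OC(=O)C(C)(C)C)CC12OCCO2.[K+] | intermediate (not isolated)
11 | (8S)-7-[(1E)-1-(tert-butyldimethylsilyloxy)-2-methylbuta-1,3-dien-1-yl]-6-methyl-1,4-dioxaspiro[4.4]non-6-en-8-yl 2,2-dimethylpropanoate | CC1=C(/C(O[Si](C)(C)C(C)(C)C)=C(/C)C=C)[C@@H](OC(=O)C(C)(C)C)CC12OCCO2 | intermediate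
12 | (8S)-7-[(1E)-1-(tert-butyldimethylsilyloxy)-2-methylbuta-1,3-dien-1-yl]-6-methyl-1,4-dioxaspiro[4.4]non-6-en-8-ol | CC1=C(/C(O[Si](C)(C)C(C)(C)C)=C(/C)C=C)[C@@H](O)CC12OCCO2 | intermediate
13 | diiodomethane | ICI | starting material
14 | (8S)-7-[(1S,2R)-1-(tert-butyldimethylsilyloxy)-2-methyl-2-vinylcyclopropyl]-6-methyl-1,4-dioxaspiro[4.4]non-6-en-8-ol | CC(C)(C)[Si](C)(C)O[C@@]1(C2=C(C)C3(OCCO3)C[C@@H]2O)C[C@]1(C)C=C | intermediate
15 | 7-[(1S,2R)-1-(tert-butyldimethylsilyloxy)-2-methyl-2-vinylcyclopropyl]-6-methyl-1,4-dioxaspiro[4.4]non-6-en-8-one (key-step precursor, cis-divinyl) | CC(C)(C)[Si](C)(C)O[C@@]1(C2=C(C)C3(OCCO3)CC2=O)C[C@]1(C)C=C | intermediate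
16 | (1R)-bicyclic vinylogous silyl ester: C4 ketone, C5=C6 TBS enol ether, C2 ethylene ketal, C8=C9 alkene (key-step product) | CC1=CC[C@@]2(C)C3(OCCO3)CC(=O)C2=C(O[Si](C)(C)C(C)(C)C)C1 | intermediate
17 | isopropylmagnesium chloride | CC(C)[Mg]Cl | starting material
18 | (1R,4R)-tertiary carbinol: C4(OH)(i-Pr), C5=C6 TBS enol ether, C2 ethylene ketal | CC1=CC[C@@]2(C)C3(OCCO3)C[C@@](O)(C(C)C)C2=C(O[Si](C)(C)C(C)(C)C)C1 | intermediate (not isolated)
19 | (1R,4R,5R)-trans-fused β-hydroxy ketone: C4(OH)(i-Pr), C6 ketone, C2 ethylene ketal | CC1=CC[C@@]2(C)C3(OCCO3)C[C@@](O)(C(C)C)[C@@H]2C(=O)C1 | intermediate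
20 | (1R,4R,5S,6S)-4,6-diol, C2 ethylene ketal | CC1=CC[C@@]2(C)C3(OCCO3)C[C@@](O)(C(C)C)[C@@H]2[C@@H](O)C1 | intermediate
21 | 4-acetoxybenzoyl chloride | CC(=O)Oc1ccc(cc1)C(Cl)=O | starting material
22 | (1R,4R,5S,6S)-C6 4-acetoxybenzoate, C2 ethylene ketal | CC1=CC[C@@]2(C)C3(OCCO3)C[C@@](O)(C(C)C)[C@@H]2[C@@H](OC(=O)c2ccc(OC(C)=O)cc2)C1 | intermediate
23 | (1R,4R,5S,6S)-C6 4-hydroxybenzoate, C2 ethylene ketal | CC1=CC[C@@]2(C)C3(OCCO3)C[C@@](O)(C(C)C)[C@@H]2[C@@H](OC(=O)c2ccc(O)cc2)C1 | intermediate (not isolated)
24 | (3R,3aS,4S,8aR)-3-hydroxy-6,8a-dimethyl-1-oxo-3-(propan-2-yl)-1,2,3,3a,4,5,8,8a-octahydroazulen-4-yl 4-hydroxybenzoate | CC1=CC[C@@]2(C)C(=O)C[C@@](O)(C(C)C)[C@@H]2[C@@H](OC(=O)c2ccc(O)cc2)C1 | target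

Total step count: 16. Longest linear sequence: 16 steps (1 → 24).

**Steps most likely to fail**

Step 12 (key step). Because the C1 methyl points at the C7 methylene in the boat, the concerted shift may need a temperature at which homolysis of the C6–C8 bond (loss of stereochemical information) or polar opening of the donor-substituted cyclopropane toward the enone competes, or at which the vinylogous silyl ester loses its silyl group. The fallback moves the rearrangement to the carbinol oxidation level. It sets out from cyclopropyl alcohol 14, which lacks the acceptor. Thermolysis of 14 in toluene should give the C4-hydroxy silyl enol ether F2 (C4–OH, C5=C6–OTBS, 1R), and oxidation of its allylic hydroxyl with MnO2 in CH2Cl2 comes back to the route at 16.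

Step 13. The carbon nucleophile may approach C4 from the face of the C1 methyl (wrong C4 configuration). The tertiary allylic alcohol next to the enol ether may ionise and lose water (Stork–Danheiser transposition). Fluoride may open the five-membered ring by retro-aldol cleavage. The fallback delivers oxygen to an alkene instead of carbon to a ketone, and is the remedy for attack syn to the C1 methyl. It sets out from 16. The organocerium adduct is deliberately hydrolysed with dilute aqueous oxalic acid to the transposed enone F3 (C4(i-Pr)=C5–C6=O), whose formation does not depend on the facial course of the addition. Weitz–Scheffer epoxidation (t-BuOOH, benzyltrimethylammonium hydroxide, THF, 0 °C) attacks C4 and should use the face the carbon nucleophile preferred, which in that case gives the epoxy ketone F4 with oxygen syn to the C1 methyl. SmI2 in THF/MeOH at −78 °C cleaves the C5–O bond to the β-hydroxy ketone, and the route is rejoined at 19.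

Step 10. Carbenoid delivery from the C4 zinc alkoxide may take the other rotamer or π-face of the enol ether (low or reversed diastereoselectivity), or methylene may also be transferred to the ring alkene under hydroxyl direction. If only the sense is reversed, the (8R) series from the enantiomeric CBS catalyst would serve, since C4 is oxidised later. The fallback replaces substrate direction by reagent control. It sets out from pivalate 11, which has no free hydroxyl. A catalytic asymmetric Simmons–Smith reaction of the silyl enol ether (Et2Zn, CH2I2, N-Boc-valylproline methyl ester [residues of like configuration, enantiomer chosen for the (1S,2R) cyclopropane], CH2Cl2, −40 °C) gives the siloxycyclopropane pivalate F1. Because C4 is a fixed stereocentre, the two cyclopropane configurations are diastereomers and are separated by chromatography. Cleavage of the pivalate with i-Bu2AlH at −78 °C returns to the route at 14.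

**Further compounds**

F1 | step 10 | (8S)-7-[(1S,2R)-1-(tert-butyldimethylsilyloxy)-2-methyl-2-vinylcyclopropyl]-6-methyl-1,4-dioxaspiro[4.4]non-6-en-8-yl 2,2-dimethylpropanoate | CC(C)(C)[Si](C)(C)O[C@@]1(C2=C(C)C3(OCCO3)C[C@@H]2OC(=O)C(C)(C)C)C[C@]1(C)C=C
F2 | step 12 | (1R,4S)-C4-hydroxy silyl enol ether: C4–OH, C5=C6 TBS enol ether, C2 ethylene ketal, C8=C9 alkene | CC1=CC[C@@]2(C)C3(OCCO3)C[C@H](O)C2=C(O[Si](C)(C)C(C)(C)C)C1
F3 | step 13 | (1R)-transposed enone: C4(i-Pr)=C5, C6 ketone, C2 ethylene ketal, C8=C9 alkene | CC1=CC[C@@]2(C)C3(OCCO3)CC(C(C)C)=C2C(=O)C1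
F4 | step 13 | 4,5-epoxy-4-isopropyl C6 ketone, epoxide oxygen syn to the C1 methyl, C2 ethylene ketal | CC1=CC[C@@]2(C)C3(OCCO3)C[C@]4(C(C)C)O[C@]24C(=O)C1
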